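**Retrosynthetic overview**
- Feature: the 21-membered ring consists of three carbons of ring A (the 1,3,5-substituted monophenol), the ether oxygen, three carbons of ring B (the hydroquinone) and an unbranched, unfunctionalised C14 bridge (C1 on ring B, C14 on ring A). C4 and C5 are plain CH2 groups with no polarity bias, so their bond can come from two formyl carbons and the resulting C=C can be hydrogenated away.
- Endgame: triol ⇐ (BBr3) trimethyl ether ⇐ (H2) macrocyclic C4=C5 alkene ⇐ (intramolecular McMurry coupling) acyclic dialdehyde ⇐ diol.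
- Arms and ether: C1–C4 come from the ring B formyl carbon plus a C3 hydroxy ylide, and C5–C14 from the ring A formyl carbon plus a C9 hydroxy ylide. The diaryl ether is made by Ullmann coupling of the ring A phenol with a ring B bromide, placed between the two Wittig operations.
- Ring order: both benzene rings are bought, and the macrocycle is the only ring formed, at step 11.

Key step: step 11

Remark: the target has no stereocentre and every C=C made on the way is later hydrogenated, so one alkene isomer is drawn in each case and either isomer serves.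

**Step 1**
Reactants: 1 9-bromononan-1-ol
Product: 2 (9-hydroxynonyl)triphenylphosphonium bromide
Conditions: PPh3, MeCN, reflux
Reagents that add atoms: triphenylphosphine, c1ccc(cc1)P(c1ccccc1)c1ccccc1
Why: SN2 quaternisation of triphenylphosphine by an unhindered primary bromide, in which the remote hydroxyl is a spectator.

**Step 2**
Reactants: 3 3-hydroxy-5-methoxybenzaldehyde
Product: 4 3-(benzyloxy)-5-methoxybenzaldehyde
Conditions: BnBr, K2CO3, DMF, rt
Reagents that add atoms: benzyl bromide, BrCc1ccccc1
Why: Williamson ether synthesis masks the acidic phenol that would quench the ylide, with a group that falls off in the hydrogenation already needed in step 4.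

**Step 3**
Reactants: 2 (9-hydroxynonyl)triphenylphosphonium bromide; 4 3-(benzyloxy)-5-methoxybenzaldehyde
Product: 6 (Z)-10-[3-(benzyloxy)-5-methoxyphenyl]dec-9-en-1-ol (Z drawn; either isomer serves), via sodium oxido ylide 5 (not isolated)
Conditions: 2, NaHMDS (2 equiv per salt), THF, −78 → 0 °C; then 4, −78 °C → rt; H2O
Reagents that add atoms: none
Why: Wittig olefination of an aromatic aldehyde with a non-stabilised ylide, in which the first equivalent of base takes the hydroxyl proton and the second the α-CH, giving the full ten-carbon arm in one C=C bond formation.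

**Step 4**
Reactants: 6 (Z)-10-[3-(benzyloxy)-5-methoxyphenyl]dec-9-en-1-ol
Product: 7 3-(10-hydroxydecyl)-5-methoxyphenol
Conditions: H2 (1 atm), Pd/C, EtOH, rt
Reagents that add atoms: none
Why: catalytic hydrogenation saturates the styrenyl alkene and hydrogenolyses the benzyl aryl ether in the same operation, leaving the methyl ether and the primary alcohol untouched.

**Step 5**
Reactants: 8 2-hydroxy-5-methoxybenzaldehyde
Product: 9 3-bromo-2-hydroxy-5-methoxybenzaldehyde
Conditions: Br2, NaOAc, AcOH, rt
Reagents that add atoms: bromine, BrBr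
Why: in this electrophilic aromatic bromination the free hydroxyl is the dominant director, and since its para position carries OMe and one ortho position carries CHO, bromine enters at C3.

**Step 6**
Reactants: 9 3-bromo-2-hydroxy-5-methoxybenzaldehyde
Product: 10 3-bromo-2,5-dimethoxybenzaldehyde
Conditions: MeI, K2CO3, DMF, rt
Reagents that add atoms: iodomethane, CI
Why: Williamson O-methylation of the phenoxide gives the same protecting group at all three oxygens, so a single deprotection suffices at the end.

**Step 7**
Reactants: 7 3-(10-hydroxydecyl)-5-methoxyphenol; 10 3-bromo-2,5-dimethoxybenzaldehyde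
Product: 11 3-[3-(10-hydroxydecyl)-5-methoxyphenoxy]-2,5-dimethoxybenzaldehyde
Conditions: CuI (cat.), N,N-dimethylglycine hydrochloride (cat.), Cs2CO3, 1,4-dioxane, 90–100 °C, Ar
Reagents that add atoms: none
Why: in this ligand-accelerated Ullmann diaryl ether synthesis Cs2CO3 deprotonates only the phenol, so a copper phenoxide rather than an alkoxide couples, while the aldehyde is non-enolisable and the tertiary amine ligand cannot condense with it.

**Step 8**
Reactants: 11 3-[3-(10-hydroxydecyl)-5-methoxyphenoxy]-2,5-dimethoxybenzaldehyde; 12 (3-hydroxypropyl)triphenylphosphonium bromide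
Product: 14 (E)-4-{3-[3-(10-hydroxydecyl)-5-methoxyphenoxy]-2,5-dimethoxyphenyl}but-3-en-1-ol (E drawn; either isomer serves), via lithium oxido ylide 13 (not isolated)
Conditions: 12 (3 equiv), n-BuLi (6 equiv), THF, 0 °C; then 11, −78 °C → rt; H2O
Reagents that add atoms: none
Why: Wittig olefination with the γ-oxido ylide adds the three missing carbons of the short arm with the hydroxyl already in place, and excess ylide absorbs the proton of the free alcohol in 11.

**Step 9**
Reactants: 14 (E)-4-{3-[3-(10-hydroxydecyl)-5-methoxyphenoxy]-2,5-dimethoxyphenyl}but-3-en-1-ol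
Product: 15 10-{3-[3-(4-hydroxybutyl)-2,5-dimethoxyphenoxy]-5-methoxyphenyl}decan-1-ol
Conditions: H2 (1 atm), Pd/C, EtOAc, rt
Reagents that add atoms: none
Why: catalytic hydrogenation of the styrenyl alkene before oxidation avoids a β,γ-unsaturated aldehyde that would slip into conjugation, and the aryl ethers are inert.

**Step 10**
Reactants: 15 10-{3-[3-(4-hydroxybutyl)-2,5-dimethoxyphenoxy]-5-methoxyphenyl}decan-1-ol
Product: 16 10-{3-[2,5-dimethoxy-3-(4-oxobutyl)phenoxy]-5-methoxyphenyl}decanal
Conditions: Dess–Martin periodinane (2.4 equiv), CH2Cl2, 0 °C → rt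
Reagents that add atoms: none
Why: Dess–Martin oxidation takes both primary alcohols to the aldehyde stage under near-neutral conditions, without over-oxidation and without touching the electron-rich arenes.

**Step 11**
Reactants: 16 10-{3-[2,5-dimethoxy-3-(4-oxobutyl)phenoxy]-5-methoxyphenyl}decanal
Product: 18 (E)-1^5,3^2,3^5-trimethoxy-2-oxa-1(1,3),3(1,3)-dibenzenacycloheptadecaphan-7-ene (macrocyclic C4=C5 alkene; E drawn; either isomer serves), via titanium pinacolate 17 (not isolated)
Conditions: TiCl3(DME)1.5 (large excess), Zn–Cu couple, DME, reflux, 4 h; then 16 in DME by syringe pump over ca. 35 h (final ca. 3 mM); reflux, further 8 h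
Reagents that add atoms: none
Why: Low-valent titanium made from TiCl3(DME)1.5 and Zn–Cu couple gives one electron to each formyl group, the two surface-bound ketyl radicals combine to form the C4–C5 bond as pinacolate 17, and at reflux both C–O bonds break to leave the alkene, driven by the strength of the Ti–O bond. The closest known reaction type is the intramolecular McMurry coupling of α,ω-dialdehydes to medium and large cycloalkenes. The 21-membered ring closes by end-to-end radical–radical union in which both reacting carbons become ring members, and because both termini sit on the same titanium surface the closure depends little on ring size. No stereocentre is kept, since the two carbinol centres of 17 vanish on deoxygenation and the E/Z geometry vanishes in step 12. The selectivity needed is intramolecular over intermolecular coupling, which slow addition into excess reagent secures by keeping the stationary concentration of free dialdehyde very low. Chemoselectivity is secured because, apart from the two unhindered aliphatic aldehydes, the substrate holds only aryl methyl ethers and a diaryl ether, which low-valent titanium does not reduce.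

**Step 12**
Reactants: 18 macrocyclic C4=C5 alkene
Product: 19 1^5,3^2,3^5-trimethoxy-2-oxa-1(1,3),3(1,3)-dibenzenacycloheptadecaphane
Conditions: H2 (1 atm), Pd/C, EtOAc, rt
Reagents that add atoms: none
Why: catalytic hydrogenation of an unhindered 1,2-disubstituted alkene turns both isomers into the same saturated C14 bridge.

**Step 13**
Reactants: 19 1^5,3^2,3^5-trimethoxy-2-oxa-1(1,3),3(1,3)-dibenzenacycloheptadecaphane
Product: 21 2-oxa-1(1,3),3(1,3)-dibenzenacycloheptadecaphane-1^5,3^2,3^5-triol (CNP0393720.0), via tris(dibromoboryl) ether 20 (not isolated)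
Conditions: BBr3 (6 equiv), CH2Cl2, −78 °C → rt, Ar; then degassed H2O, 0 °C
Reagents that add atoms: none
Why: in this Lewis-acid cleavage of aryl methyl ethers bromide attacks each boron-activated O–CH3 carbon, whereas the diaryl ether has no sp3 carbon to attack and survives, and air is excluded on work-up to protect the hydroquinone.

**Compound list**
1 | 9-bromononan-1-ol | OCCCCCCCCCBr | starting material
2 | (9-hydroxynonyl)triphenylphosphonium bromide | OCCCCCCCCC[P+](c1ccccc1)(c1ccccc1)c1ccccc1.[Br-] | intermediate
3 | 3-hydroxy-5-methoxybenzaldehyde | COc1cc(O)cc(C=O)c1 | starting material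
4 | 3-(benzyloxy)-5-methoxybenzaldehyde | COc1cc(OCc2ccccc2)cc(C=O)c1 | intermediate
5 | sodium 9-(triphenyl-λ5-phosphanylidene)nonan-1-olate (oxido ylide, not isolated) | [Na+].[O-]CCCCCCCCC=P(c1ccccc1)(c1ccccc1)c1ccccc1 | intermediate
6 | (Z)-10-[3-(benzyloxy)-5-methoxyphenyl]dec-9-en-1-ol | COc1cc(OCc2ccccc2)cc(/C=C\CCCCCCCCO)c1 | intermediate
7 | 3-(10-hydroxydecyl)-5-methoxyphenol | COc1cc(O)cc(CCCCCCCCCCO)c1 | intermediate
8 | 2-hydroxy-5-methoxybenzaldehyde | COc1ccc(O)c(C=O)c1 | starting material
9 | 3-bromo-2-hydroxy-5-methoxybenzaldehyde | COc1cc(Br)c(O)c(C=O)c1 | intermediate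
10 | 3-bromo-2,5-dimethoxybenzaldehyde | COc1cc(Br)c(OC)c(C=O)c1 | intermediate
11 | 3-[3-(10-hydroxydecyl)-5-methoxyphenoxy]-2,5-dimethoxybenzaldehyde | COc1cc(CCCCCCCCCCO)cc(Oc2cc(OC)cc(C=O)c2OC)c1 | intermediate
12 | (3-hydroxypropyl)triphenylphosphonium bromide | OCCC[P+](c1ccccc1)(c1ccccc1)c1ccccc1.[Br-] | starting material
13 | lithium 3-(triphenyl-λ5-phosphanylidene)propan-1-olate (oxido ylide, not isolated) | [Li+].[O-]CCC=P(c1ccccc1)(c1ccccc1)c1ccccc1 | intermediate
14 | (E)-4-{3-[3-(10-hydroxydecyl)-5-methoxyphenoxy]-2,5-dimethoxyphenyl}but-3-en-1-ol | COc1cc(CCCCCCCCCCO)cc(Oc2cc(OC)cc(/C=C/CCO)c2OC)c1 | intermediate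
15 | 10-{3-[3-(4-hydroxybutyl)-2,5-dimethoxyphenoxy]-5-methoxyphenyl}decan-1-ol | COc1cc(CCCCCCCCCCO)cc(Oc2cc(OC)cc(CCCCO)c2OC)c1 | intermediate
16 | 10-{3-[2,5-dimethoxy-3-(4-oxobutyl)phenoxy]-5-methoxyphenyl}decanal | COc1cc(CCCCCCCCCC=O)cc(Oc2cc(OC)cc(CCCC=O)c2OC)c1 | intermediate
17 | macrocyclic titanium 7,8-pinacolate (surface-bound, drawn with one Ti, diastereomer mixture, not isolated) | COc1cc2cc(c1)Oc1cc(OC)cc(c1OC)CCCC1O[Ti]OC1CCCCCCCCC2 | intermediate
18 | (E)-1^5,3^2,3^5-trimethoxy-2-oxa-1(1,3),3(1,3)-dibenzenacycloheptadecaphan-7-ene | COc1cc2cc(c1)Oc1cc(OC)cc(c1OC)CCC/C=C/CCCCCCCCC2 | intermediate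
19 | 1^5,3^2,3^5-trimethoxy-2-oxa-1(1,3),3(1,3)-dibenzenacycloheptadecaphane | COc1cc2cc(c1)Oc1cc(OC)cc(c1OC)CCCCCCCCCCCCCC2 | intermediate
20 | 1^5,3^2,3^5-tris(dibromoboryloxy)-2-oxa-1(1,3),3(1,3)-dibenzenacycloheptadecaphane (not isolated) | BrB(Br)Oc1cc2cc(c1)Oc1cc(OB(Br)Br)cc(c1OB(Br)Br)CCCCCCCCCCCCCC2 | intermediate
21 | 2-oxa-1(1,3),3(1,3)-dibenzenacycloheptadecaphane-1^5,3^2,3^5-triol (CNP0393720.0) | Oc1cc2cc(c1)Oc1cc(O)cc(c1O)CCCCCCCCCCCCCC2 | target

**Totals**
Total step count: 13.
Longest linear sequence: 10 steps (step 1 or 2, then 3, 4 and 7–13).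

**Steps most likely to fail**

1. Step 11 (McMurry macrocyclisation).
   - Risk: intermolecular ketyl coupling to dimers and oligomers may outrun ring closure. The reaction may also stall at the pinacolate stage, or simply reduce the formyl groups.
   - Fallback: it sets out from dialdehyde 16. Both formyl groups are methylenated with Ph3P=CH2 (MePPh3Br, KOt-Bu, THF, 0 °C) to give the α,ω-diene 2,5-dimethoxy-1-[3-methoxy-5-(undec-10-en-1-yl)phenoxy]-3-(pent-4-en-1-yl)benzene F1.
   - Ring-closing metathesis (second-generation Grubbs catalyst, CH2Cl2, reflux, high dilution) then expels ethene and forms the same C4=C5 bond. The route is rejoined at 18.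

2. Step 7 (Ullmann coupling).
   - Risk: oxidative addition at the bromide flanked by an ortho methoxy group may be slow. Protodebromination, or attrition of the aldehyde and the free alcohol at high temperature, could then compete.
   - Fallback: it reverses the role of ring B and sets out from bromide 10. Miyaura borylation (B2pin2, Pd(dppf)Cl2, KOAc, dioxane, 85 °C) gives 2,5-dimethoxy-3-(4,4,5,5-tetramethyl-1,3,2-dioxaborolan-2-yl)benzaldehyde F2.
   - Periodate cleavage of the pinacol ester (NaIO4, NH4OAc, acetone–H2O) gives (3-formyl-2,5-dimethoxyphenyl)boronic acid F3.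
   - Chan–Lam–Evans coupling of F3 with phenol 7 (Cu(OAc)2, pyridine, 4 Å molecular sieves, CH2Cl2, air, rt) forms the diaryl ether at room temperature. The route is rejoined at 11.

3. Step 8 (Wittig with the γ-oxido ylide).
   - Risk: the ylide may collapse to the cyclic oxaphospholane. Proton exchange with the substrate alcohol may also leave the ortho-substituted aldehyde incompletely converted.
   - Fallback: it replaces olefination by carbonyl addition and sets out from 11. Excess allylmagnesium bromide (THF, 0 °C) gives racemic 1-{3-[3-(10-hydroxydecyl)-5-methoxyphenoxy]-2,5-dimethoxyphenyl}but-3-en-1-ol F4.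
   - Hydroboration–oxidation (9-BBN, THF; then NaOH, H2O2) gives racemic 1-{3-[3-(10-hydroxydecyl)-5-methoxyphenoxy]-2,5-dimethoxyphenyl}butane-1,4-diol F5.
   - Acid-assisted hydrogenolysis of the electron-rich benzylic C–O bond (H2, Pd/C, EtOH, cat. HCl) removes the extra hydroxyl. The route is rejoined at 15, so step 9 is bypassed.

**Further compounds**
F1 | step 11 | 2,5-dimethoxy-1-[3-methoxy-5-(undec-10-en-1-yl)phenoxy]-3-(pent-4-en-1-yl)benzene | COc1cc(CCCCCCCCCC=C)cc(Oc2cc(OC)cc(CCCC=C)c2OC)c1
F2 | step 7 | 2,5-dimethoxy-3-(4,4,5,5-tetramethyl-1,3,2-dioxaborolan-2-yl)benzaldehyde | COc1cc(C=O)c(OC)c(B2OC(C)(C)C(C)(C)O2)c1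
F3 | step 7 | (3-formyl-2,5-dimethoxyphenyl)boronic acid | COc1cc(C=O)c(OC)c(B(O)O)c1
F4 | step 8 | 1-{3-[3-(10-hydroxydecyl)-5-methoxyphenoxy]-2,5-dimethoxyphenyl}but-3-en-1-ol (racemic) | COc1cc(CCCCCCCCCCO)cc(Oc2cc(OC)cc(C(O)CC=C)c2OC)c1
F5 | step 8 | 1-{3-[3-(10-hydroxydecyl)-5-methoxyphenoxy]-2,5-dimethoxyphenyl}butane-1,4-diol (racemic) | COc1cc(CCCCCCCCCCO)cc(Oc2cc(OC)cc(C(O)CCCO)c2OC)c1
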